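The readings stem from a simulated flask on assumed constants, and the scatter is random.

A small charge of starting material opened the meeting on this series, in which the enzyme turns starting material into target and target goes on to over-reaction product.

| flask | starting material | enzyme | remark | time |
|---|---|---|---|---|
| blue | 4.8 mM | 10 µM | run made earlier |  |
| grey | 310 mM | 10 µM | run made earlier |  |
| east | 6.0 mM | 10 µM |  | 20 min |
| south | 20 mM | 10 µM |  | 20 min |
| north-east | 60 mM | 10 µM |  | 20 min |
| north-west | 200 mM | 10 µM |  | 20 min |
| south-east | 500 mM | 10 µM |  | 20 min |

| run | time / min | target / % | starting material / % |
|---|---|---|---|
| blue | 2.00 | 52 | 44 |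
| blue | 4.00 | 63 | 18 |
| blue | 6.00 | 59 | 5 |
| blue | 8.00 | 49 | 3 |
| blue | 10.0 | 43 | 0 |
| grey | 2.00 | 1 | 95 |
| grey | 4.00 | 6 | 95 |
| grey | 6.00 | 8 | 90 |
| grey | 8.00 | 12 | 90 |
| grey | 10.0 | 11 | 84 |

(each reading ± 2 percentage points)

- steps under discussion: starting material + enzyme -> target + enzyme; target -> over-reaction product
- "hardly changes" means that all values lie within two and a half points (for a concentration: within two and a half percent of the largest)

- amount of target at the end, in percent of the starting material charged for east, south, north-east, north-west, south-east, in this order
- how the row runs (rises, then falls / rises all the way / falls, then rises / falls all the way / hardly changes)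

The analyst reported that the blue run read 0% starting material and 43% target at 10.0 min, so by difference about 57.0% of the charge had passed on to over-reaction product. The analyst proposed replacing the target curve of the blue run by its mean over those minutes, 48.9%, assuming that target loses a fixed share of itself each minute. That gives 8.58 min: the mean stock of target divided by what it loses per minute, the target lifetime.

The chair carried this to east, whose charge lies near that of blue. Blue's 43%, taken for east and left to sink for a further 10.0 min, comes to 13.4%.

The second speaker took the large charges. The grey run lost 16.0% of its charge in 10.0 min, a feed of 0.0160 min⁻¹, though that is a single reading with its scatter of 2 percentage points. A stock so fed climbs towards feed times lifetime, its steady state. The speaker tried the lifetime from blue on grey: this reckoning gives 9.45% at 10.0 min, and the reading was 11%. Assuming the same millimoles per minute in south-east, the speaker took them as a smaller share of that flask's charge, 0.00992 min⁻¹, which gives 7.68% there. With both ends low, the meeting expected a row that rises, then falls.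

The forecast gave 14.7%, 17.3%, 29%, 18.3% and 7.6%, and the shape rises, then falls, holding that at large charges “zero-order feed balances decay”. Its figure for east stands above the chair's 13.4%.

The flasks gave 13.8%, 18.0%, 29.0%, 16.7% and 7.33%: rises, then falls.

    starting material + enzyme → target + enzyme, rate k1*[starting material]*[enzyme]/(1 + ([starting material]/Km1) + ([target]/Kp1)) (7.40 mM, 16.0 mM, k = 1100 M⁻¹ s⁻¹)
    target → over-reaction product (k = 0.00190 s⁻¹)

South-east ended with 81.3% of its charge still starting material, and the lifetime reckoning of 7.68% stands against 7.33% target. That low figure in south-east comes from two things acting together: the term in starting material below the line of the enzyme's rate, and target passing on to over-reaction product. Without that term south-east ends at 22.0%, and without that step at 18.3%. On north-west the same lifetime gives 19.2%, and the flask gave 16.7%.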